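## The problem

The target 38 is made of two halves that share no ring: a 6-methoxy-8-methyl-2H-chromene (benzene ring A fused to pyran ring B) and a cis-1,2-dimethylcyclopentane (ring C), tied together by the bridge C2–CH2–C(=O)–CH2–C1'. C2', the ring neighbour of C1', carries a (Z)-4-hydroxy-4-methylpent-2-enoyl group. All three stereocentres are fully substituted: C2 (R) is a tertiary allylic aryl ether, and C1' and C2' (both S) are adjacent quaternary carbons with cis methyl groups. C2 and C1' are three acyclic atoms apart, so neither half can steer the other; each must be set by a reagent and the halves joined as single enantiomers. Inside ring C the cis relation is best locked by a ring fusion. The bridge ketone is β to the aryloxy oxygen, so an enolate or strong acid invites retro-oxa-Michael opening of ring B and loss of C2. Ring B also ionises at C2 and opens electrocyclically in light, the two ketones are 1,5-related and can aldolise, and the Z-enone can isomerise or close onto its tertiary hydroxyl. The feature that makes the key step possible is that both non-methyl carbon substituents of C2 begin with a two-carbon unit, C3=C4 of ring B and the CH2–C(=O) arm. Both can be traced to vinyl groups, which turns C2 into a prochiral carbinol carbon with two enantiotopic vinyls, facing a third vinyl on ring A at the future C4a.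

## Retrosynthesis

**38 to 37.** The Z-alkene is made last, by syn addition of hydrogen to the ynone 37. This keeps the isomerisation-prone Z-γ-hydroxy enone out of every earlier step. The forward reaction must stop at the alkene and leave C3=C4 alone.

**37 to 33 and 35.** The bond between the acyl carbon on C2' and the alkyne is cut, through the propargylic alcohol 36. The acyl carbon arrives as the aldehyde of 33 and the alkyne as iodoalkyne 35, one step from 2-methylbut-3-yn-2-ol 34. Adding an acetylide to an acid derivative on C2' would instead meet the more reactive bridge ketone. The forward reaction must be aldehyde-selective and non-basic, because 33 holds an enolisable β-aryloxy ketone.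

**33 to 31.** The aldehyde is traced through alcohol 32 to the silyl ether 31. This costs two functional-group steps, justified in the next paragraph.

**31 to 16 and 30.** The C(=O)–CH2 bond on the ring C side is cut. The C(=O)–CH2 bond on the ring B side would need a carbanion next to C2, which would expel the aryloxide. The CH2 next to C1' lies between two quaternary carbons and is closed to substitution chemistry. A primary radical released by decarboxylation of the N-hydroxyphthalimide ester 30 and captured by an acylnickel from thioester 16 fits this site. The C2' substituent of 30 must be inert to that radical. With a propargylic alkyne on C2', the C1'–CH2 radical would be a cis-locked hex-5-ynyl radical, and 5-exo-dig closure would rebuild a bicyclo[3.3.0]octane. The carbon is therefore carried as CH2OSi.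

**30 to 17.** Ester 30 comes from acid 29, and 29 from lactone 26 by opening and silylation. Lactone 26 comes from ozonolysis of silyl enol ether 23, which cuts one ring of a cis-bicyclo[3.3.0]octane. The enol CH becomes the C2' carbinol carbon and the enol C–O carbon becomes the carboxyl that is later lost as CO2. Enol ether 23 comes from meso ketone 21, and 21 from the dione 17 through monoketal 18. Both quaternary carbons, their methyls and the cis relation are bought with 17. The forward sequence only has to choose between the two enantiotopic α-CH2 groups of 21.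

**16 to 11.** Thioester 16 comes from acid 15, 15 from alcohol 13, and 13 from anti-Markovnikov hydration of the vinyl group of 11. The forward hydroboration must prefer the monosubstituted vinyl over the cis-disubstituted styrenyl C3=C4.

**11 to 10 (key).** The C3=C4 bond is cut to give the triene 10, an aryl ether of a divinyl carbinol with no stereocentre. Ring B and C2 are formed together by enantioselective ring-closing metathesis. Other ways to a tertiary aryl ether stereocentre (oxa-Michael closure, allylic substitution) would place the stereo-determining step next to the sensitive ketone.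

**10 to 1, 7.** The vinyl on ring A is cut back to the bromide 9. The aryl C–O bond of 9 is cut to the dienol 7 and the diaryliodonium salt 6. The ring is too electron-rich for SNAr, and the tertiary doubly allylic carbinol cannot act as an electrophile without ionising. Salt 6 comes from iodide 4, 4 from bromoaniline 2, and 2 from 4-methoxy-2-methylaniline 1. The vinyl group is added after the arylation because the peracid used to make 6 would epoxidise a styrene.

## Roads not taken

All three alternatives address ring C only. None sets C2, so each would replace steps 10–15 of the route below and not the key step.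

Alternative 1: The cut removes the two C–CH3 bonds of ring C. N-Benzyl cis-cyclopentane-1,2-dicarboximide A1 would be enolised and methylated twice (LDA, MeI) to the meso dimethyl imide A2.
- Merits: cheap materials, a cis relation enforced by the five-membered imide, and a C2' carbon already at the acid oxidation level, from which an alkynyl ketone could be reached without the reduction–oxidation detour of steps 13, 17, 18 and 21.
- Weak points: the second methylation makes a quaternary centre beside an existing one through a hindered ring-fusion enolate. A2 is meso, so an enantioselective differentiation of the two carbonyls is still owed. The carbonyl on C1' must be reduced to CH2 and then joined to an acyl carbon at the most hindered site of the molecule.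
- Comparison: the chosen plan also passes through a meso compound (21) and pays for a stoichiometric chiral base, so the two are level on that count. Against the better C2' oxidation level of A2, the chosen plan sets quaternary centres that are bought and not made, and a CH2 radical precursor that falls out of the ring cleavage at the right length.

Alternative 2: Ring C would arise by contraction of a cyclohexane. C1' would be made quaternary by a Claisen rearrangement that transfers chirality from a secondary allylic carbinol. The derived epoxide A3 would then be opened by a Lewis acid at its tertiary carbon while the ring CH2 migrates anti, giving aldehyde A4.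
- Merits: the sequence is stereospecific, needs no chiral base at low temperature, and delivers C2' directly as the aldehyde with the C1' arm as a protected two-carbon chain. In certainty of absolute configuration this road is better than step 12 of the chosen plan.
- Weak points: hydride shift competes with ring-CH2 migration. The epoxidation must be face-selective beside a quaternary carbon. Making and rearranging the cyclohexenyl precursor takes more steps than 17 to 30. The aldehyde of A4 would still have to be masked before any radical is generated on the C1' arm, so the endgame is not shortened.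
- Comparison: the chosen plan answers with a shorter ring C sequence, at the price of a less predictable enantioselective deprotonation.

Alternative 3: The cut removes the C2'–C(acyl) and C1'–CH2 bonds. Irradiation of the enantiopure dioxinone A5, of the required handedness, with 1,2-dimethylcyclopentene A6 would give the cyclobutane photoadduct A7. Retro-aldol opening of A7 would lead to keto acid A8.
- Merits: both quaternary centres and both side-arm carbons form in one step, cis by necessity and without regiochemical ambiguity because A6 is symmetric. A8 carries the same CH2COOH arm that the chosen route uses for the radical coupling. In bond-forming economy this road is better than the chosen plan.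
- Weak points: a (2+2) photocycloaddition onto a tetrasubstituted alkene creates two quaternary carbons at once. Its facial selectivity rests on a remote acetal centre of an excited enone. The acyl group arrives as a methyl ketone, from which aldol condensation would give the E-enone, so the Z-hydroxy enone would need further manipulation.
- Comparison: the chosen plan answers with a thermal, scalable ring C source and an aldehyde that leads through the ynone to the Z-alkene.

Key step: step 6

Assumption (step 6): the biphenolate molybdenum complex is used as the enantiomer that favours (R)-11.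

Assumption (step 12): the lithium amide of (R,R)-bis(1-phenylethyl)amine is taken to remove the α-hydrogen that leads to 23; if the sense is the reverse, the (S,S)-amine is used.

## Route

Step 1
Reactants: 1 4-methoxy-2-methylaniline
Product: 2 2-bromo-4-methoxy-6-methylaniline
Conditions: NBS, MeCN, 0 °C
Reagents that add atoms: N-bromosuccinimide, O=C1CCC(=O)N1Br
Why: Electrophilic aromatic bromination; the amino group is the strongest director, its para position holds OMe and one ortho position holds CH3, so bromine should enter at the free ortho carbon.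

Step 2
Reactants: 2 2-bromo-4-methoxy-6-methylaniline
Product: 4 1-bromo-2-iodo-5-methoxy-3-methylbenzene, via arenediazonium tosylate 3 (not isolated)
Conditions: TsOH·H2O, NaNO2, KI, MeCN/H2O, 10 °C to rt
Reagents that add atoms: potassium iodide, [K+].[I-]
Why: Sandmeyer-type iododediazoniation; iodide reduces the diazonium ion and traps the aryl radical without copper, and the two ortho substituents do not hinder loss of N2.

Step 3
Reactants: 4 1-bromo-2-iodo-5-methoxy-3-methylbenzene
Product: 6 (2-bromo-4-methoxy-6-methylphenyl)(2,4,6-trimethoxyphenyl)iodonium tosylate, via hydroxy(tosyloxy)iodoarene 5 (not isolated)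
Conditions: mCPBA, TsOH·H2O, MeCN, 50 °C; then 1,3,5-trimethoxybenzene, rt
Reagents that add atoms: 1,3,5-trimethoxybenzene, COc1cc(OC)cc(OC)c1; 4-methylbenzenesulfonic acid monohydrate, Cc1ccc(S(=O)(=O)O)cc1.O
Why: One-pot oxidation of the aryl iodide to the hypervalent iodine tosylate and electrophilic substitution of trimethoxybenzene at iodine, the standard preparation of aryl(trimethoxyphenyl)iodonium salts, which accepts hindered and electron-rich iodoarenes.

Step 4
Reactants: 7 3-methylpenta-1,4-dien-3-ol; 6 (2-bromo-4-methoxy-6-methylphenyl)(2,4,6-trimethoxyphenyl)iodonium tosylate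
Product: 9 1-bromo-5-methoxy-3-methyl-2-[(3-methylpenta-1,4-dien-3-yl)oxy]benzene, via sodium alkoxide 8 (not isolated)
Conditions: NaH, toluene, 0 °C; then 6, rt to 40 °C
Reagents that add atoms: none
Why: Metal-free O-arylation of an alkoxide by a diaryliodonium salt (ligand exchange at iodine, then ligand coupling); the tertiary alkoxide has no α-hydrogen to be oxidised, the more electron-rich trimethoxyphenyl group stays on iodine, and with both ortho positions of the transferred ring blocked no aryne can form.

Step 5
Reactants: 9 1-bromo-5-methoxy-3-methyl-2-[(3-methylpenta-1,4-dien-3-yl)oxy]benzene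
Product: 10 1-ethenyl-5-methoxy-3-methyl-2-[(3-methylpenta-1,4-dien-3-yl)oxy]benzene
Conditions: potassium vinyltrifluoroborate, Pd(dppf)Cl2 (5 mol %), Cs2CO3, THF/H2O, 70 °C
Reagents that add atoms: potassium vinyltrifluoroborate, C=C[B-](F)(F)F.[K+]
Why: Suzuki–Miyaura vinylation of an aryl bromide; the chelating dppf ligand leaves little room for alkene insertion, so transmetallation with the vinylborate should outrun a Heck closure onto a neighbouring vinyl group, and the basic medium leaves the ionisable tertiary ether alone.

Step 6
Reactants: 10 1-ethenyl-5-methoxy-3-methyl-2-[(3-methylpenta-1,4-dien-3-yl)oxy]benzene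
Product: 11 (2R)-2-ethenyl-6-methoxy-2,8-dimethyl-2H-chromene
Conditions: Mo(N-2,6-iPr2C6H3)(CHCMe2Ph)[3,3'-tBu2-5,5',6,6'-Me4-biphenyl-2,2'-diolate] (5 mol %, enantiomer that gives the (R)-chromene), benzene (0.05 M), 22 °C, N2 stream, dark
Reagents that add atoms: none
Why: Olefin metathesis by a chiral hexavalent molybdenum alkylidene: the neophylidene exchanges with the unhindered styrenyl CH=CH2 of 10, the resulting arylmethylidene adds (2+2) to one vinyl group on the carbinol carbon, and cycloreversion of the molybdacyclobutane releases 11 and Mo=CH2, which re-enters the cycle with loss of ethene. The closest known reaction type is the molybdenum-catalysed enantioselective desymmetrising ring-closing metathesis of trienyl tertiary ethers, which includes 2H-chromene formation. Ring B closes as a six-membered ring by ring-closing metathesis with the new C3=C4 bond inside the ring; closure between the two carbinol vinyls would give a cyclopropene and cannot compete. C2 is the only new stereocentre and is set by the catalyst alone, since 10 has none: the biphenolate and the arylimido ligand form a chiral pocket that distinguishes the two enantiotopic vinyl groups when the metallacyclobutane forms. The step needs initiation at the styrene, which the fully substituted carbon beside the other two vinyls secures. It also needs the product not to re-enter through its remaining hindered vinyl group, because ring-opening and reclosure onto C4 would interconvert the enantiomers; ethene is therefore swept out and the reaction stopped at full conversion. Dilution suppresses cross-metathesis dimers, and the substrate must be dry and free of protic impurities.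

Step 7
Reactants: 11 (2R)-2-ethenyl-6-methoxy-2,8-dimethyl-2H-chromene
Product: 13 2-[(2R)-6-methoxy-2,8-dimethyl-2H-chromen-2-yl]ethan-1-ol, via B-alkyl-9-borabicyclononane 12 (not isolated)
Conditions: 9-BBN, THF, 0 °C to rt; then H2O2, aq NaOH, 0 °C
Reagents that add atoms: hydrogen peroxide, OO
Why: Hydroboration–oxidation; the bulky borane adds to the terminal carbon of the monosubstituted vinyl far faster than to the cis-disubstituted styrenyl C3=C4, and terminal boron cannot eliminate the aryloxide.

Step 8
Reactants: 13 2-[(2R)-6-methoxy-2,8-dimethyl-2H-chromen-2-yl]ethan-1-ol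
Product: 15 2-[(2R)-6-methoxy-2,8-dimethyl-2H-chromen-2-yl]acetic acid, via aldehyde 14 (not isolated)
Conditions: TEMPO (20 mol %), PhI(OAc)2, MeCN/H2O, rt
Reagents that add atoms: water, O
Why: Oxoammonium-mediated oxidation of a primary alcohol through the aldehyde hydrate to the acid; the near-neutral medium spares the styrenyl alkene and gives the β-aryloxy aldehyde no base with which to eliminate.

Step 9
Reactants: 15 2-[(2R)-6-methoxy-2,8-dimethyl-2H-chromen-2-yl]acetic acid
Product: 16 S-(pyridin-2-yl) 2-[(2R)-6-methoxy-2,8-dimethyl-2H-chromen-2-yl]ethanethioate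
Conditions: 2,2'-dipyridyl disulfide, PPh3, CH2Cl2, rt
Reagents that add atoms: 2,2'-dipyridyl disulfide, c1ccc(SSc2ccccn2)nc1
Why: Redox condensation through an acyloxyphosphonium ion that is captured by pyridine-2-thiolate; it runs without added base, so the β-aryloxy acyl compound is not exposed to enolisation.

Step 10
Reactants: 17 cis-1,5-dimethylbicyclo[3.3.0]octane-3,7-dione
Product: 18 cis-1,5-dimethylbicyclo[3.3.0]octane-3,7-dione mono(2,2-dimethylpropane-1,3-diyl ketal)
Conditions: 2,2-dimethylpropane-1,3-diol (1 equiv), TsOH (cat.), benzene, reflux, Dean–Stark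
Reagents that add atoms: 2,2-dimethylpropane-1,3-diol, CC(C)(CO)CO
Why: Acid-catalysed ketalisation; the two carbonyl groups are homotopic, so the monoketal is a single compound, and recovered dione and bisketal can be recycled.

Step 11
Reactants: 18 cis-1,5-dimethylbicyclo[3.3.0]octane-3,7-dione mono(2,2-dimethylpropane-1,3-diyl ketal)
Product: 21 cis-1,5-dimethylbicyclo[3.3.0]octan-3-one, via hydrazone 19 (not isolated), via deoxygenated ketal 20 (not isolated)
Conditions: N2H4·H2O, KOH, diethylene glycol, 130 to 200 °C; then 2 M HCl, THF, rt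
Reagents that add atoms: water, O
Why: Wolff–Kishner reduction of the free ketone, to which the ketal is inert, followed by acid hydrolysis of the ketal; the product is meso, so no stereochemical question arises.

Step 12
Reactants: 21 cis-1,5-dimethylbicyclo[3.3.0]octan-3-one
Product: 23 trimethyl{[(3aR,6aS)-3a,6a-dimethyl-1,3a,4,5,6,6a-hexahydropentalen-2-yl]oxy}silane, via lithium enolate 22 (not isolated)
Conditions: (R,R)-bis(1-phenylethyl)amine·HCl, n-BuLi (2 equiv), THF, –78 °C; TMSCl, then 21, –100 °C
Reagents that add atoms: chlorotrimethylsilane, C[Si](C)(C)Cl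
Why: Enantioselective deprotonation of a meso ketone by a C2-symmetric chiral lithium amide with internal silyl quench, a reaction established for cis-bicyclo[3.3.0]octan-3-ones; the choice between the two enantiotopic α-CH2 groups fixes the absolute configuration of both quaternary carbons at once, and the LiCl formed from the amine salt is part of the selective aggregate.

Step 13
Reactants: 23 trimethyl{[(3aR,6aS)-3a,6a-dimethyl-1,3a,4,5,6,6a-hexahydropentalen-2-yl]oxy}silane
Product: 26 (4aS,7aS)-4a,7a-dimethylhexahydrocyclopenta[c]pyran-3(1H)-one, via methoxy hydroperoxide 24 (not isolated), via hydroxy acid 25 (not isolated)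
Conditions: O3, CH2Cl2/MeOH, –78 °C; NaBH4, –78 °C to rt; then 2 M HCl
Reagents that add atoms: ozone, [O-][O+]=O
Why: Ozonolysis of a silyl enol ether gives a silyl ester at the oxygenated carbon and a methanol-trapped carbonyl oxide at the other; borohydride reduces the latter to the primary alcohol, and acidification closes the six-membered lactone. The quaternary carbons are not involved.

Step 14
Reactants: 26 (4aS,7aS)-4a,7a-dimethylhexahydrocyclopenta[c]pyran-3(1H)-one
Product: 29 2-[(1S,2S)-2-{[(tert-butyldimethylsilyl)oxy]methyl}-1,2-dimethylcyclopentyl]acetic acid, via potassium carboxylate 27 (not isolated), via bis-silyl derivative 28 (not isolated)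
Conditions: KOH, MeOH/H2O, 50 °C, evaporate; TBSCl, imidazole, DMF, rt; K2CO3, MeOH/THF/H2O, rt; citric acid to pH 4
Reagents that add atoms: potassium hydroxide, [K+].[OH-]; tert-butyldimethylsilyl chloride, CC(C)(C)[Si](C)(C)Cl
Why: Saponification, silylation of the salt at both oxygens and selective methanolysis of the labile silyl ester, the usual way to protect a hydroxy acid that would otherwise relactonise.

Step 15
Reactants: 29 2-[(1S,2S)-2-{[(tert-butyldimethylsilyl)oxy]methyl}-1,2-dimethylcyclopentyl]acetic acid
Product: 30 1,3-dioxoisoindolin-2-yl 2-[(1S,2S)-2-{[(tert-butyldimethylsilyl)oxy]methyl}-1,2-dimethylcyclopentyl]acetate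
Conditions: N-hydroxyphthalimide, DIC, DMAP (cat.), CH2Cl2, rt
Reagents that add atoms: N-hydroxyphthalimide, O=C1c2ccccc2C(=O)N1O
Why: Carbodiimide esterification to the redox-active ester; the CH2 spacer keeps the carboxyl accessible despite the neighbouring quaternary carbons.

Step 16
Reactants: 16 S-(pyridin-2-yl) 2-[(2R)-6-methoxy-2,8-dimethyl-2H-chromen-2-yl]ethanethioate; 30 1,3-dioxoisoindolin-2-yl 2-[(1S,2S)-2-{[(tert-butyldimethylsilyl)oxy]methyl}-1,2-dimethylcyclopentyl]acetate
Product: 31 1-[(1S,2S)-2-{[(tert-butyldimethylsilyl)oxy]methyl}-1,2-dimethylcyclopentyl]-3-[(2R)-6-methoxy-2,8-dimethyl-2H-chromen-2-yl]propan-2-one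
Conditions: NiCl2(dme) (10 mol %), 4,4'-di-tert-butyl-2,2'-bipyridine (11 mol %), Zn, THF/DMA, rt
Reagents that add atoms: none
Why: Nickel-catalysed reductive cross-electrophile coupling of an S-2-pyridyl thioester with an N-hydroxyphthalimide ester: low-valent nickel inserts into the C(acyl)–S bond, single-electron reduction of 30 releases CO2 and a primary radical, and radical capture and reductive elimination give the ketone. The radical has only a silyloxymethyl neighbour and therefore no intramolecular trap, and no stereocentre is touched.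

Step 17
Reactants: 31 1-[(1S,2S)-2-{[(tert-butyldimethylsilyl)oxy]methyl}-1,2-dimethylcyclopentyl]-3-[(2R)-6-methoxy-2,8-dimethyl-2H-chromen-2-yl]propan-2-one
Product: 32 1-[(1S,2S)-2-(hydroxymethyl)-1,2-dimethylcyclopentyl]-3-[(2R)-6-methoxy-2,8-dimethyl-2H-chromen-2-yl]propan-2-one
Conditions: HF·pyridine, pyridine, THF, 0 °C to rt
Reagents that add atoms: none
Why: Fluoride desilylation in a buffered, non-basic medium; basic fluoride is avoided because an enolate of the β-aryloxy ketone could open ring B.

Step 18
Reactants: 32 1-[(1S,2S)-2-(hydroxymethyl)-1,2-dimethylcyclopentyl]-3-[(2R)-6-methoxy-2,8-dimethyl-2H-chromen-2-yl]propan-2-one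
Product: 33 (1S,2S)-2-{3-[(2R)-6-methoxy-2,8-dimethyl-2H-chromen-2-yl]-2-oxopropyl}-1,2-dimethylcyclopentane-1-carbaldehyde
Conditions: Dess–Martin periodinane, NaHCO3, CH2Cl2, 0 °C to rt
Reagents that add atoms: none
Why: Hypervalent iodine oxidation of a primary alcohol under buffered neutral conditions; the aldehyde has no α-hydrogen, and the absence of acid or base keeps the keto aldehyde from aldolising, so it is used directly.

Step 19
Reactants: 34 2-methylbut-3-yn-2-ol
Product: 35 4-iodo-2-methylbut-3-yn-2-ol
Conditions: NIS, AgNO3 (10 mol %), acetone, rt, dark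
Reagents that add atoms: N-iodosuccinimide, O=C1CCC(=O)N1I
Why: Silver-catalysed iodination of a terminal alkyne through the silver acetylide; the tertiary hydroxyl does not interfere.

Step 20
Reactants: 33 (1S,2S)-2-{3-[(2R)-6-methoxy-2,8-dimethyl-2H-chromen-2-yl]-2-oxopropyl}-1,2-dimethylcyclopentane-1-carbaldehyde; 35 4-iodo-2-methylbut-3-yn-2-ol
Product: 36 1-[(1S,2S)-2-(1,4-dihydroxy-4-methylpent-2-yn-1-yl)-1,2-dimethylcyclopentyl]-3-[(2R)-6-methoxy-2,8-dimethyl-2H-chromen-2-yl]propan-2-one
Conditions: CrCl2 (5 equiv), NiCl2 (2 mol %), THF/DMF, rt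
Reagents that add atoms: none
Why: Nozaki–Hiyama–Kishi alkynylation; alkynyl reagents of trivalent chromium add to aldehydes and not to ketones and are too weakly basic to enolise the β-aryloxy ketone or to be quenched by the tertiary hydroxyl. The new carbinol centre forms as a mixture that the next step removes.

Step 21
Reactants: 36 1-[(1S,2S)-2-(1,4-dihydroxy-4-methylpent-2-yn-1-yl)-1,2-dimethylcyclopentyl]-3-[(2R)-6-methoxy-2,8-dimethyl-2H-chromen-2-yl]propan-2-one
Product: 37 4-hydroxy-1-[(1S,2S)-2-{3-[(2R)-6-methoxy-2,8-dimethyl-2H-chromen-2-yl]-2-oxopropyl}-1,2-dimethylcyclopentyl]-4-methylpent-2-yn-1-one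
Conditions: Dess–Martin periodinane, NaHCO3, CH2Cl2, 0 °C
Reagents that add atoms: none
Why: Oxidation of the secondary propargylic alcohol to the ynone; the tertiary alcohol cannot be oxidised and the buffer prevents cyclisation of the γ-hydroxy ynone.

Step 22
Reactants: 37 4-hydroxy-1-[(1S,2S)-2-{3-[(2R)-6-methoxy-2,8-dimethyl-2H-chromen-2-yl]-2-oxopropyl}-1,2-dimethylcyclopentyl]-4-methylpent-2-yn-1-one
Product: 38 (2Z)-4-hydroxy-1-[(1S,2S)-2-{3-[(2R)-6-methoxy-2,8-dimethyl-2H-chromen-2-yl]-2-oxopropyl}-1,2-dimethylcyclopentyl]-4-methylpent-2-en-1-one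
Conditions: H2 (1 atm), Pd/CaCO3–Pb(OAc)2, quinoline, EtOAc, 0 °C, dark
Reagents that add atoms: none
Why: Semihydrogenation on lead-poisoned palladium adds H2 syn to the alkyne and so gives the Z-enone; the cis-disubstituted C3=C4 of ring B is not reduced on this catalyst, and the reaction is stopped after one equivalent of hydrogen.

## Compound list

1 | 4-methoxy-2-methylaniline | COc1ccc(N)c(C)c1 | starting material
2 | 2-bromo-4-methoxy-6-methylaniline | COc1cc(C)c(N)c(Br)c1 | intermediate
3 | 2-bromo-4-methoxy-6-methylbenzenediazonium 4-methylbenzenesulfonate | COc1cc(C)c([N+]#N)c(Br)c1.Cc1ccc(S(=O)(=O)[O-])cc1 | intermediate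
4 | 1-bromo-2-iodo-5-methoxy-3-methylbenzene | COc1cc(C)c(I)c(Br)c1 | intermediate
5 | 1-bromo-2-[hydroxy(tosyloxy)iodo]-5-methoxy-3-methylbenzene | COc1cc(C)c(I(O)OS(=O)(=O)c2ccc(C)cc2)c(Br)c1 | intermediate
6 | (2-bromo-4-methoxy-6-methylphenyl)(2,4,6-trimethoxyphenyl)iodonium 4-methylbenzenesulfonate | COc1cc(C)c([I+]c2c(OC)cc(OC)cc2OC)c(Br)c1.Cc1ccc(S(=O)(=O)[O-])cc1 | intermediate
7 | 3-methylpenta-1,4-dien-3-ol | C=CC(C)(O)C=C | starting material
8 | sodium 3-methylpenta-1,4-dien-3-olate | C=CC(C)([O-])C=C.[Na+] | intermediate
9 | 1-bromo-5-methoxy-3-methyl-2-[(3-methylpenta-1,4-dien-3-yl)oxy]benzene | COc1cc(C)c(OC(C)(C=C)C=C)c(Br)c1 | intermediate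
10 | 1-ethenyl-5-methoxy-3-methyl-2-[(3-methylpenta-1,4-dien-3-yl)oxy]benzene | COc1cc(C)c(OC(C)(C=C)C=C)c(C=C)c1 | intermediate
11 | (2R)-2-ethenyl-6-methoxy-2,8-dimethyl-2H-chromene | COc1cc(C)c2c(c1)C=C[C@@](C)(C=C)O2 | intermediate
12 | 9-{2-[(2R)-6-methoxy-2,8-dimethyl-2H-chromen-2-yl]ethyl}-9-borabicyclo[3.3.1]nonane | COc1cc(C)c2c(c1)C=C[C@@](C)(CCB3C4CCCC3CCC4)O2 | intermediate
13 | 2-[(2R)-6-methoxy-2,8-dimethyl-2H-chromen-2-yl]ethan-1-ol | COc1cc(C)c2c(c1)C=C[C@@](C)(CCO)O2 | intermediate
14 | 2-[(2R)-6-methoxy-2,8-dimethyl-2H-chromen-2-yl]acetaldehyde | COc1cc(C)c2c(c1)C=C[C@@](C)(CC=O)O2 | intermediate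
15 | 2-[(2R)-6-methoxy-2,8-dimethyl-2H-chromen-2-yl]acetic acid | COc1cc(C)c2c(c1)C=C[C@@](C)(CC(=O)O)O2 | intermediate
16 | S-(pyridin-2-yl) 2-[(2R)-6-methoxy-2,8-dimethyl-2H-chromen-2-yl]ethanethioate | COc1cc(C)c2c(c1)C=C[C@@](C)(CC(=O)Sc3ccccn3)O2 | intermediate
17 | cis-1,5-dimethylbicyclo[3.3.0]octane-3,7-dione (meso) | O=C1C[C@]2(C)CC(=O)C[C@]2(C)C1 | starting material
18 | cis-1,5-dimethylbicyclo[3.3.0]octane-3,7-dione mono(2,2-dimethylpropane-1,3-diyl ketal) | O=C1C[C@]2(C)CC3(C[C@]2(C)C1)OCC(C)(C)CO3 | intermediate
19 | hydrazone of 18 at the free carbonyl group | NN=C1C[C@]2(C)CC3(C[C@]2(C)C1)OCC(C)(C)CO3 | intermediate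
20 | cis-1,5-dimethylbicyclo[3.3.0]octan-3-one 2,2-dimethylpropane-1,3-diyl ketal | C1C[C@]2(C)CC3(C[C@]2(C)C1)OCC(C)(C)CO3 | intermediate
21 | cis-1,5-dimethylbicyclo[3.3.0]octan-3-one (meso) | O=C1C[C@]2(C)CCC[C@]2(C)C1 | intermediate
22 | lithium (3aR,6aS)-3a,6a-dimethyl-1,3a,4,5,6,6a-hexahydropentalen-2-olate | [Li]OC1=C[C@@]2(C)CCC[C@@]2(C)C1 | intermediate
23 | trimethyl{[(3aR,6aS)-3a,6a-dimethyl-1,3a,4,5,6,6a-hexahydropentalen-2-yl]oxy}silane | C[Si](C)(C)OC1=C[C@@]2(C)CCC[C@@]2(C)C1 | intermediate
24 | trimethylsilyl 2-{(1S,2S)-2-[hydroperoxy(methoxy)methyl]-1,2-dimethylcyclopentyl}acetate (both epimers at the peroxy carbon) | C[Si](C)(C)OC(=O)C[C@]1(C)CCC[C@]1(C)C(OC)OO | intermediate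
25 | 2-[(1S,2S)-2-(hydroxymethyl)-1,2-dimethylcyclopentyl]acetic acid | OC(=O)C[C@]1(C)CCC[C@]1(C)CO | intermediate
26 | (4aS,7aS)-4a,7a-dimethylhexahydrocyclopenta[c]pyran-3(1H)-one | O=C1C[C@]2(C)CCC[C@]2(C)CO1 | intermediate
27 | potassium 2-[(1S,2S)-2-(hydroxymethyl)-1,2-dimethylcyclopentyl]acetate | [K+].[O-]C(=O)C[C@]1(C)CCC[C@]1(C)CO | intermediate
28 | tert-butyldimethylsilyl 2-[(1S,2S)-2-{[(tert-butyldimethylsilyl)oxy]methyl}-1,2-dimethylcyclopentyl]acetate | CC(C)(C)[Si](C)(C)OC(=O)C[C@]1(C)CCC[C@]1(C)CO[Si](C)(C)C(C)(C)C | intermediate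
29 | 2-[(1S,2S)-2-{[(tert-butyldimethylsilyl)oxy]methyl}-1,2-dimethylcyclopentyl]acetic acid | OC(=O)C[C@]1(C)CCC[C@]1(C)CO[Si](C)(C)C(C)(C)C | intermediate
30 | 1,3-dioxoisoindolin-2-yl 2-[(1S,2S)-2-{[(tert-butyldimethylsilyl)oxy]methyl}-1,2-dimethylcyclopentyl]acetate | O=C(ON1C(=O)c2ccccc2C1=O)C[C@]1(C)CCC[C@]1(C)CO[Si](C)(C)C(C)(C)C | intermediate
31 | 1-[(1S,2S)-2-{[(tert-butyldimethylsilyl)oxy]methyl}-1,2-dimethylcyclopentyl]-3-[(2R)-6-methoxy-2,8-dimethyl-2H-chromen-2-yl]propan-2-one | COc1cc(C)c2c(c1)C=C[C@@](C)(CC(=O)C[C@]1(C)CCC[C@]1(C)CO[Si](C)(C)C(C)(C)C)O2 | intermediate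
32 | 1-[(1S,2S)-2-(hydroxymethyl)-1,2-dimethylcyclopentyl]-3-[(2R)-6-methoxy-2,8-dimethyl-2H-chromen-2-yl]propan-2-one | COc1cc(C)c2c(c1)C=C[C@@](C)(CC(=O)C[C@]1(C)CCC[C@]1(C)CO)O2 | intermediate
33 | (1S,2S)-2-{3-[(2R)-6-methoxy-2,8-dimethyl-2H-chromen-2-yl]-2-oxopropyl}-1,2-dimethylcyclopentane-1-carbaldehyde | COc1cc(C)c2c(c1)C=C[C@@](C)(CC(=O)C[C@]1(C)CCC[C@]1(C)C=O)O2 | intermediate
34 | 2-methylbut-3-yn-2-ol | CC(C)(O)C#C | starting material
35 | 4-iodo-2-methylbut-3-yn-2-ol | CC(C)(O)C#CI | intermediate
36 | 1-[(1S,2S)-2-(1,4-dihydroxy-4-methylpent-2-yn-1-yl)-1,2-dimethylcyclopentyl]-3-[(2R)-6-methoxy-2,8-dimethyl-2H-chromen-2-yl]propan-2-one (both carbinol epimers) | COc1cc(C)c2c(c1)C=C[C@@](C)(CC(=O)C[C@]1(C)CCC[C@]1(C)C(O)C#CC(C)(C)O)O2 | intermediate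
37 | 4-hydroxy-1-[(1S,2S)-2-{3-[(2R)-6-methoxy-2,8-dimethyl-2H-chromen-2-yl]-2-oxopropyl}-1,2-dimethylcyclopentyl]-4-methylpent-2-yn-1-one | COc1cc(C)c2c(c1)C=C[C@@](C)(CC(=O)C[C@]1(C)CCC[C@]1(C)C(=O)C#CC(C)(C)O)O2 | intermediate
38 | (2Z)-4-hydroxy-1-[(1S,2S)-2-{3-[(2R)-6-methoxy-2,8-dimethyl-2H-chromen-2-yl]-2-oxopropyl}-1,2-dimethylcyclopentyl]-4-methylpent-2-en-1-one | COc1cc(C)c2c(c1)C=C[C@@](C)(CC(=O)C[C@]1(C)CCC[C@]1(C)C(=O)/C=C\C(C)(C)O)O2 | target

## Step count and least certain steps

Total: 22 steps. Longest linear sequence: 15 steps (steps 1–9, 16–18 and 20–22). The ring C branch (steps 10–15) and the alkyne branch (step 19) are shorter.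

**Step 6 (key).** The most likely failure is insufficient discrimination between the two enantiotopic vinyl groups. Erosion of the enantiomeric purity is also possible if the catalyst re-enters through the remaining vinyl group of the product and reopens ring B. The fallback gives up asymmetric catalysis. From 10, ring closure with the second-generation Hoveyda–Grubbs catalyst RuCl2(H2IMes)(=CH-C6H4-2-OiPr) in CH2Cl2 at 40 °C would give 11 together with its mirror image (2S)-2-ethenyl-6-methoxy-2,8-dimethyl-2H-chromene F1. Hydroboration–oxidation as in step 7 would give 13 together with 2-[(2S)-6-methoxy-2,8-dimethyl-2H-chromen-2-yl]ethan-1-ol F2. Preparative chromatography on a chiral stationary phase at this alcohol stage returns to 13.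

**Step 16.** The hindered primary radical may be captured too slowly by nickel and end up reduced or dimerised. Low-valent nickel may also insert into the allylic C2–O bond of ring B, and the thioester may homocouple. The fallback replaces the radical coupling by a polar acylation. From 29, hypervalent iodine iododecarboxylation (PhI(OAc)2, I2, cyclohexane, hν) gives tert-butyl{[(1S,2R)-2-(iodomethyl)-1,2-dimethylcyclopentyl]methoxy}dimethylsilane F3. Magnesium insertion (Mg, Et2O) gives the Grignard reagent {[(1R,2S)-2-{[(tert-butyldimethylsilyl)oxy]methyl}-1,2-dimethylcyclopentyl]methyl}magnesium iodide F4. F4 is acylated once by the chelating thioester 16 at –78 °C (Mukaiyama ketone synthesis), which returns to 31.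

**Step 12.** Discrimination of the enantiotopic α-hydrogens may be incomplete, because the angular methyl groups alter the shape on which the known selectivity rests. The fallback is a resolution. From 21, LDA and TMSCl give 23 mixed with its mirror image trimethyl{[(3aS,6aR)-3a,6a-dimethyl-1,3a,4,5,6,6a-hexahydropentalen-2-yl]oxy}silane F5. Ozonolysis and reduction as in step 13 give 26 mixed with (4aR,7aR)-4a,7a-dimethylhexahydrocyclopenta[c]pyran-3(1H)-one F6. Aminolysis with (S)-1-phenylethylamine and AlMe3 gives two separable amides: 2-[(1S,2S)-2-(hydroxymethyl)-1,2-dimethylcyclopentyl]-N-[(1S)-1-phenylethyl]acetamide F7 and 2-[(1R,2R)-2-(hydroxymethyl)-1,2-dimethylcyclopentyl]-N-[(1S)-1-phenylethyl]acetamide F8. Acid-catalysed relactonisation of F7 (TsOH, toluene, reflux) returns to 26.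

**Step 4.** Ligand coupling at iodine may be slow for a ring with two ortho substituents, and aryl transfer from the wrong ligand or decomposition of the electron-rich salt may take over. The fallback forms the C–O bond at the carbinol carbon instead. From 2, diazotisation as in step 2 gives 3, which is hydrolysed (Cu2O, Cu(NO3)2, H2O) to 2-bromo-4-methoxy-6-methylphenol F9. Copper-catalysed propargylic etherification (CuCl2, DBU, MeCN, 0 °C) uses methyl (3-methylpent-1-en-4-yn-3-yl) carbonate F10, made from commercial 3-methylpent-1-en-4-yn-3-ol with n-BuLi and ClCO2Me. It gives 1-bromo-5-methoxy-3-methyl-2-[(3-methylpent-1-en-4-yn-3-yl)oxy]benzene F11. Semihydrogenation of the terminal alkyne (Pd/CaCO3–Pb(OAc)2, quinoline, H2) returns to 9.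

**Step 5.** The arylpalladium intermediate may insert into a neighbouring vinyl group (5-exo Heck closure to a benzofuran) before it transmetallates. The fallback avoids palladium. From 9, bromine–lithium exchange (n-BuLi, THF, –78 °C) and DMF give 5-methoxy-3-methyl-2-[(3-methylpenta-1,4-dien-3-yl)oxy]benzaldehyde F12. Wittig methylenation (Ph3P=CH2, THF, 0 °C) returns to 10.

**Step 22.** Over-reduction of the enone, Z-to-E isomerisation on the catalyst or in light, and closure of the Z-hydroxy enone to its cyclic hemiketal during isolation are the likely losses. The fallback sets the Z-alkene before the C–C bond is made. Diimide reduction of 35 (2-nitrobenzenesulfonohydrazide, Et3N) gives (Z)-4-iodo-2-methylbut-3-en-2-ol F13. Nozaki–Hiyama–Kishi coupling of F13 with aldehyde 33 (CrCl2, NiCl2 cat., DMSO) gives 1-[(1S,2S)-2-[(2Z)-1,4-dihydroxy-4-methylpent-2-en-1-yl]-1,2-dimethylcyclopentyl]-3-[(2R)-6-methoxy-2,8-dimethyl-2H-chromen-2-yl]propan-2-one F14. Oxidation of the allylic alcohol (MnO2, CH2Cl2) returns to 38.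

## Further compounds

F1 | step 6 | (2S)-2-ethenyl-6-methoxy-2,8-dimethyl-2H-chromene | COc1cc(C)c2c(c1)C=C[C@](C)(C=C)O2
F2 | step 6 | 2-[(2S)-6-methoxy-2,8-dimethyl-2H-chromen-2-yl]ethan-1-ol | COc1cc(C)c2c(c1)C=C[C@](C)(CCO)O2
F3 | step 16 | tert-butyl{[(1S,2R)-2-(iodomethyl)-1,2-dimethylcyclopentyl]methoxy}dimethylsilane | IC[C@]1(C)CCC[C@]1(C)CO[Si](C)(C)C(C)(C)C
F4 | step 16 | {[(1R,2S)-2-{[(tert-butyldimethylsilyl)oxy]methyl}-1,2-dimethylcyclopentyl]methyl}magnesium iodide | I[Mg]C[C@]1(C)CCC[C@]1(C)CO[Si](C)(C)C(C)(C)C
F5 | step 12 | trimethyl{[(3aS,6aR)-3a,6a-dimethyl-1,3a,4,5,6,6a-hexahydropentalen-2-yl]oxy}silane | C[Si](C)(C)OC1=C[C@]2(C)CCC[C@]2(C)C1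
F6 | step 12 | (4aR,7aR)-4a,7a-dimethylhexahydrocyclopenta[c]pyran-3(1H)-one | O=C1C[C@@]2(C)CCC[C@@]2(C)CO1
F7 | step 12 | 2-[(1S,2S)-2-(hydroxymethyl)-1,2-dimethylcyclopentyl]-N-[(1S)-1-phenylethyl]acetamide | C[C@H](NC(=O)C[C@]1(C)CCC[C@]1(C)CO)c1ccccc1
F8 | step 12 | 2-[(1R,2R)-2-(hydroxymethyl)-1,2-dimethylcyclopentyl]-N-[(1S)-1-phenylethyl]acetamide | C[C@H](NC(=O)C[C@@]1(C)CCC[C@@]1(C)CO)c1ccccc1
F9 | step 4 | 2-bromo-4-methoxy-6-methylphenol | COc1cc(C)c(O)c(Br)c1
F10 | step 4 | methyl (3-methylpent-1-en-4-yn-3-yl) carbonate (racemic) | COC(=O)OC(C)(C=C)C#C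
F11 | step 4 | 1-bromo-5-methoxy-3-methyl-2-[(3-methylpent-1-en-4-yn-3-yl)oxy]benzene (racemic) | COc1cc(C)c(OC(C)(C=C)C#C)c(Br)c1
F12 | step 5 | 5-methoxy-3-methyl-2-[(3-methylpenta-1,4-dien-3-yl)oxy]benzaldehyde | COc1cc(C)c(OC(C)(C=C)C=C)c(C=O)c1
F13 | step 22 | (Z)-4-iodo-2-methylbut-3-en-2-ol | CC(C)(O)/C=C\I
F14 | step 22 | 1-[(1S,2S)-2-[(2Z)-1,4-dihydroxy-4-methylpent-2-en-1-yl]-1,2-dimethylcyclopentyl]-3-[(2R)-6-methoxy-2,8-dimethyl-2H-chromen-2-yl]propan-2-one (both carbinol epimers) | COc1cc(C)c2c(c1)C=C[C@@](C)(CC(=O)C[C@]1(C)CCC[C@]1(C)C(O)/C=C\C(C)(C)O)O2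
A1 | alternative 1 | N-benzyl cis-cyclopentane-1,2-dicarboximide (meso) | O=C1N(Cc2ccccc2)C(=O)[C@H]2CCC[C@@H]12
A2 | alternative 1 | N-benzyl cis-1,2-dimethylcyclopentane-1,2-dicarboximide (meso) | O=C1N(Cc2ccccc2)C(=O)[C@@]2(C)CCC[C@@]12C
A3 | alternative 2 | tert-butyl{2-[1,2-dimethyl-7-oxabicyclo[4.1.0]heptan-2-yl]ethoxy}dimethylsilane, epoxide oxygen cis to the silyloxyethyl arm | CC(C)(C)[Si](C)(C)OCC[C@]1(C)CCC[C@@H]2O[C@]12C
A4 | alternative 2 | cis-1,2-dimethyl-2-[2-(tert-butyldimethylsilyloxy)ethyl]cyclopentane-1-carbaldehyde | CC(C)(C)[Si](C)(C)OCC[C@]1(C)CCC[C@]1(C)C=O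
A5 | alternative 3 | enantiopure 2-tert-butyl-6-methyl-4H-1,3-dioxin-4-one (hand of the acetal centre not drawn here or in A7) | O=C1OC(C(C)(C)C)OC(C)=C1
A6 | alternative 3 | 1,2-dimethylcyclopentene | CC1=C(C)CCC1
A7 | alternative 3 | cis-anti-cis tricyclic photoadduct of A5 and A6 | O=C1OC(C(C)(C)C)O[C@@]2(C)[C@@H]1[C@]3(C)CCC[C@@]32C
A8 | alternative 3 | 2-[(1S,2S)-2-acetyl-1,2-dimethylcyclopentyl]acetic acid | OC(=O)C[C@]1(C)CCC[C@]1(C)C(C)=O
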